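## Retrosynthetic overview

1. Target 25 ⇐ (10S)-10,11-diol 23 (side-chain epoxide closed last, with inversion at C10) ⇐ enone 18 (C1 acetate by α'-acetoxylation; ring epoxide by hydroxyl-directed epoxidation of the C2 allylic alcohol, then re-oxidation).
2. Key step, C5–O bond: [4+2] cycloaddition of singlet oxygen to the carvone-derived siloxy diene 14 gives a bicyclic endoperoxide anti to the C6 side chain; Mitsunobu inversion with tiglic acid then sets the 5β-tiglate.
3. C7–C8 bond: Shapiro vinyllithium from the carvone-derived methyl ketone adds to hydroxy lactone 4 (from L-malic acid, which supplies C10); C8 is set from C10 by anti-selective hydroxyl-directed reduction.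
4. Ring order: cyclohexenone bought in (R)-carvone → dioxolane (diol protection) → transient endoperoxide ring (cycloaddition) → ring epoxide → side-chain epoxide.

Convention: ring C1 (OAc), C2 (C=O), C3 (Me), C4, C5 (O-tiglate), C6 (side chain); side chain C7(=C14H2)–C8–C9–C10–C11(Me)2. β = ring face of the C6 side chain, α = the opposite face.
Assumption: (R)-(−)-carvone and L-malic acid are the only chiral purchases; tigloyl chloride, tiglic acid, 2,4,6-triisopropylbenzenesulfonyl hydrazide and 2-bromomesitylene are commercial.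

## Route

Step 1
Reactants: 1 L-malic acid
Product: 2 (S)-2-(2,2-dimethyl-5-oxo-1,3-dioxolan-4-yl)acetic acid
Conditions: Me2C(OMe)2, p-TsOH (cat.), rt
Reagents that add atoms: 2,2-dimethoxypropane, COC(C)(C)OC
Why: Acid-catalysed transketalisation closes the five-membered dioxolanone on the α-hydroxy acid unit only, leaving the other carboxylic acid free and the stereocenter untouched.

Step 2
Reactants: 2 (S)-2-(2,2-dimethyl-5-oxo-1,3-dioxolan-4-yl)acetic acid
Product: 4 (S)-4-hydroxy-5,5-dimethyldihydrofuran-2(3H)-one, via dihydroxy acid 3 (not isolated)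
Conditions: MeMgBr (5 equiv), THF, −20 → 0 °C; 2 M HCl, rt
Reagents that add atoms: methylmagnesium bromide, C[Mg]Br
Why: Grignard double addition to the activated dioxolanone carbonyl (the free acid is protected as its magnesium carboxylate) gives the tertiary alcohol, which lactonises on acid work-up with the (S) centre retained.

Step 3
Reactants: 5 (R)-(−)-carvone
Product: 7 (R)-5-acetyl-2-methylcyclohex-2-en-1-one, via ozonide 6 (not isolated)
Conditions: O3 (1.0 equiv), CH2Cl2, −78 °C; PPh3, −78 °C → rt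
Reagents that add atoms: ozone, [O-][O+]=O
Why: Ozonolysis (1,3-dipolar cycloaddition/cycloreversion) cleaves the electron-rich 1,1-disubstituted alkene selectively over the conjugated enone; the stereocenter is not touched.

Step 4
Reactants: 7 (R)-5-acetyl-2-methylcyclohex-2-en-1-one
Product: 8 (E)-2,4,6-triisopropylbenzenesulfonylhydrazone of the acetyl group of 7
Conditions: 2,4,6-(i-Pr)3C6H2SO2NHNH2 (1.0 equiv), THF, rt
Reagents that add atoms: 2,4,6-triisopropylbenzenesulfonyl hydrazide, CC(C)c1cc(C(C)C)c(S(=O)(=O)NN)c(C(C)C)c1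
Why: Hydrazone condensation is much faster at the unhindered saturated methyl ketone than at the conjugated, α-methylated ring carbonyl.

Step 5
Reactants: 8 trisylhydrazone; 4 (S)-4-hydroxy-5,5-dimethyldihydrofuran-2(3H)-one
Product: 10 (R)-5-[(S)-5,6-dihydroxy-6-methyl-3-oxohept-1-en-2-yl]-2-methylcyclohex-2-en-1-one, via vinyllithium enolate 9 (not isolated)
Conditions: mesityllithium (2,4,6-Me3C6H2Li, 2.1 equiv; from 2-bromomesitylene, t-BuLi), THF, −78 °C; n-BuLi (1.1 equiv), −78 → 0 °C; −78 °C, add 4 (pre-treated with mesityllithium, 1.0 equiv); AcOH, −78 °C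
Reagents that add atoms: none
Why: Shapiro reaction with the ring enone masked in situ as its kinetic lithium enolate (amine-free, non-nucleophilic base): the hydrazone dianion loses sulfinate and N2 to give the 1,1-disubstituted vinyllithium, which adds once to the lactone carbonyl (adduct stable at −78 °C); no stereocenter is created and C6 and C10 are untouched.

Step 6
Reactants: 10 β-hydroxy enone
Product: 11 (R)-5-[(3S,5S)-3,5,6-trihydroxy-6-methylhept-1-en-2-yl]-2-methylcyclohex-2-en-1-one
Conditions: Me4NBH(OAc)3 (5 equiv), MeCN/AcOH (1:1), −30 °C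
Reagents that add atoms: none
Why: Evans–Saksena hydroxyl-directed reduction: the acetoxyborohydride bound to the C10 hydroxyl delivers hydride intramolecularly through a chair transition state to give the 1,3-anti (8S) alcohol, and the ring enone, which has no directing hydroxyl, is not reduced.

Step 7
Reactants: 11 (8S,10S)-triol
Product: 12 (R)-5-{(3S)-3-hydroxy-4-[(4S)-2,2,5,5-tetramethyl-1,3-dioxolan-4-yl]but-1-en-2-yl}-2-methylcyclohex-2-en-1-one
Conditions: Me2C(OMe)2, PPTS (cat.), CH2Cl2, rt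
Reagents that add atoms: 2,2-dimethoxypropane, COC(C)(C)OC
Why: Thermodynamic ketalisation takes the 10,11-diol as a five-membered dioxolane because the anti-1,3-diol would need a strained twist-boat dioxane, so only the C8 hydroxyl stays free.

Step 8
Reactants: 12 acetonide alcohol
Product: 13 8-O-tiglate of 12
Conditions: tigloyl chloride, DMAP, pyridine, CH2Cl2, 0 °C → rt
Reagents that add atoms: tigloyl chloride, C/C=C(\C)C(=O)Cl
Why: DMAP-catalysed acylation of the only free hydroxyl proceeds with retention at C8 and without E/Z erosion of the tiglate.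

Step 9
Reactants: 13 C8 tiglate enone
Product: 14 linear trimethylsilyl dienol ether of 13 (2-silyloxy, C2=C3 and C4=C5)
Conditions: MeMgBr (1.3 equiv), FeCl3 (5 mol %), Et2O, −20 °C; TMSCl, Et3N, HMPA
Reagents that add atoms: chlorotrimethylsilane, C[Si](C)(C)Cl
Why: Thermodynamic γ-enolisation (Krafft–Holton conditions): the iron ate base removes a C5 proton rather than adding to the enone, and O-silylation traps the linear dienolate; no stereocenter is affected.

Step 10
Reactants: 14 siloxy diene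
Product: 17 5α-hydroxy enone (5-OH trans to the C6 side chain; 8S-tiglate and 10,11-acetonide retained), via endoperoxide 15 (not isolated), via silylperoxy enone 16 (not isolated)
Conditions: O2, tetraphenylporphyrin (cat.), hν, CH2Cl2, −78 °C; PPh3, −78 °C → rt; AcOH/THF/H2O, rt
Reagents that add atoms: oxygen, O=O
Why: Key [4+2] cycloaddition (hetero-Diels–Alder) of singlet oxygen to the ring-locked s-cis siloxy diene occurs on the face opposite the C6 side chain, forming the C5–O bond α; silyl migration opens the peroxy ketal to the enone, and PPh3 then mild acid reduce and desilylate.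

Step 11
Reactants: 17 5α-hydroxy enone
Product: 18 5β,8-bis-tiglate enone
Conditions: tiglic acid, PPh3, DIAD, toluene, 0 °C → rt
Reagents that add atoms: tiglic acid, C/C=C(\C)C(=O)O
Why: Mitsunobu esterification is an SN2 displacement of the alkoxyphosphonium by tiglate, so C5 is inverted to the 5β configuration (cis to the side chain) while the ester is installed.

Step 12
Reactants: 18 bis-tiglate enone
Product: 19 1α-acetoxy-5β,8-bis-tiglate enone
Conditions: Mn(OAc)3·2H2O (3 equiv), benzene, reflux (Dean–Stark)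
Reagents that add atoms: manganese triacetate dihydrate, CC(=O)[O-].CC(=O)[O-].CC(=O)[O-].[Mn+3].O.O
Why: α'-Acetoxylation of the enone through its manganese enolate transfers acetate to C1 on the face opposite the adjacent C6 side chain, giving the trans (1α) acetate, which is also the thermodynamically favoured equatorial epimer.

Step 13
Reactants: 19 α'-acetoxy enone
Product: 20 2β-allylic alcohol of 19
Conditions: NaBH4, CeCl3·7H2O, MeOH, −78 °C
Reagents that add atoms: none
Why: Luche 1,2-reduction by axial hydride attack from the α face (as for carvone → cis-carveol, reinforced by the pseudoaxial 5β-tiglate) gives the equatorial 2β alcohol, trans to the C1 acetate.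

Step 14
Reactants: 20 2β-allylic alcohol
Product: 21 3β,4β-epoxy-2β-alcohol
Conditions: VO(acac)2 (5 mol %), t-BuOOH, CH2Cl2, 0 °C → rt
Reagents that add atoms: tert-butyl hydroperoxide, CC(C)(C)OO
Why: Hydroxyl-directed epoxidation delivers oxygen from the vanadium alkoxide to the same (β) face as the C2 hydroxyl, and the other alkenes (allylic ester, tiglates) have no free allylic hydroxyl and are left alone.

Step 15
Reactants: 21 epoxy alcohol
Product: 22 1α-acetoxy-3β,4β-epoxy-2-ketone 5β,8-bis-tiglate 10,11-acetonide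
Conditions: Dess–Martin periodinane, CH2Cl2, rt
Reagents that add atoms: none
Why: Mild, non-basic alcohol oxidation restores the C2 ketone without epimerising C1 or opening the epoxide.

Step 16
Reactants: 22 epoxy ketone acetonide
Product: 23 the corresponding (10S)-10,11-diol
Conditions: AcOH/H2O (4:1), 40 °C
Reagents that add atoms: none
Why: Mild acid hydrolysis removes the dioxolane; the α,β-epoxy ketone is deactivated toward acid opening and the cis-disposed 5β-tiglate cannot participate from the back side.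

Step 17
Reactants: 23 (10S)-10,11-diol
Product: 25 target CNP0407453.3, via secondary triflate 24 (not isolated)
Conditions: Tf2O (1.1 equiv), 2,6-lutidine, CH2Cl2, −78 → 0 °C
Reagents that add atoms: none
Why: Selective triflation of the secondary C10 hydroxyl is followed by intramolecular SN2 (3-exo-tet) attack of the neighbouring tertiary hydroxyl, closing the epoxide with inversion to (10R) under a hindered base too weak to enolise the α-acetoxy ketone.

## Compound list

1 | L-malic acid | OC(=O)C[C@H](O)C(=O)O | starting material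
2 | (S)-2-(2,2-dimethyl-5-oxo-1,3-dioxolan-4-yl)acetic acid | CC1(C)O[C@@H](CC(=O)O)C(=O)O1 | intermediate
3 | (S)-3,4-dihydroxy-4-methylpentanoic acid | OC(=O)C[C@H](O)C(C)(C)O | intermediate (not isolated)
4 | (S)-4-hydroxy-5,5-dimethyldihydrofuran-2(3H)-one | CC1(C)OC(=O)C[C@@H]1O | intermediate
5 | (R)-(−)-carvone | C=C(C)[C@@H]1CC=C(C)C(=O)C1 | starting material
6 | 3-methyl-3-[(1R)-4-methyl-5-oxocyclohex-3-en-1-yl]-1,2,4-trioxolane (ozonide) | CC1(OCOO1)[C@@H]1CC=C(C)C(=O)C1 | intermediate (not isolated)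
7 | (R)-5-acetyl-2-methylcyclohex-2-en-1-one | CC(=O)[C@@H]1CC=C(C)C(=O)C1 | intermediate
8 | (E)-2,4,6-triisopropylbenzenesulfonylhydrazone of the acetyl group of 7 | C/C(=N\NS(=O)(=O)c1c(C(C)C)cc(C(C)C)cc1C(C)C)[C@@H]1CC=C(C)C(=O)C1 | intermediate
9 | C7 vinyllithium / C2 lithium enolate of the carvone core | [Li]C(=C)[C@@H]1CC=C(C)C(O[Li])=C1 | intermediate (not isolated)
10 | (R)-5-[(S)-5,6-dihydroxy-6-methyl-3-oxohept-1-en-2-yl]-2-methylcyclohex-2-en-1-one | C=C([C@@H]1CC=C(C)C(=O)C1)C(=O)C[C@H](O)C(C)(C)O | intermediate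
11 | (R)-5-[(3S,5S)-3,5,6-trihydroxy-6-methylhept-1-en-2-yl]-2-methylcyclohex-2-en-1-one | C=C([C@@H]1CC=C(C)C(=O)C1)[C@H](C[C@H](O)C(C)(C)O)O | intermediate
12 | (R)-5-{(3S)-3-hydroxy-4-[(4S)-2,2,5,5-tetramethyl-1,3-dioxolan-4-yl]but-1-en-2-yl}-2-methylcyclohex-2-en-1-one | C=C([C@@H]1CC=C(C)C(=O)C1)[C@H](C[C@@H]1OC(C)(C)OC1(C)C)O | intermediate
13 | 8-O-tiglate of 12 | C=C([C@@H]1CC=C(C)C(=O)C1)[C@H](C[C@@H]1OC(C)(C)OC1(C)C)OC(=O)/C(C)=C/C | intermediate
14 | linear trimethylsilyl dienol ether of 13 (C2–OSiMe3, C2=C3, C4=C5) | C=C([C@@H]1C=CC(C)=C(O[Si](C)(C)C)C1)[C@H](C[C@@H]1OC(C)(C)OC1(C)C)OC(=O)/C(C)=C/C | intermediate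
15 | 2α,5α-endoperoxide of 14 (2β-OSiMe3) | C=C([C@@H]1[C@@H]2C=C(C)[C@@](O[Si](C)(C)C)(OO2)C1)[C@H](C[C@@H]1OC(C)(C)OC1(C)C)OC(=O)/C(C)=C/C | intermediate (not isolated)
16 | 5α-(trimethylsilylperoxy) enone | C=C([C@@H]1[C@@H](OO[Si](C)(C)C)C=C(C)C(=O)C1)[C@H](C[C@@H]1OC(C)(C)OC1(C)C)OC(=O)/C(C)=C/C | intermediate (not isolated)
17 | 5α-hydroxy enone (8S-tiglate, 10,11-acetonide) | C=C([C@@H]1[C@@H](O)C=C(C)C(=O)C1)[C@H](C[C@@H]1OC(C)(C)OC1(C)C)OC(=O)/C(C)=C/C | intermediate
18 | 5β,8-bis-tiglate enone | C=C([C@@H]1[C@H](OC(=O)/C(C)=C/C)C=C(C)C(=O)C1)[C@H](C[C@@H]1OC(C)(C)OC1(C)C)OC(=O)/C(C)=C/C | intermediate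
19 | 1α-acetoxy-5β,8-bis-tiglate enone | C=C([C@@H]1[C@H](OC(=O)/C(C)=C/C)C=C(C)C(=O)[C@H]1OC(C)=O)[C@H](C[C@@H]1OC(C)(C)OC1(C)C)OC(=O)/C(C)=C/C | intermediate
20 | 2β-allylic alcohol of 19 | C=C([C@@H]1[C@H](OC(=O)/C(C)=C/C)C=C(C)[C@H](O)[C@H]1OC(C)=O)[C@H](C[C@@H]1OC(C)(C)OC1(C)C)OC(=O)/C(C)=C/C | intermediate
21 | 3β,4β-epoxy-2β-alcohol | C=C([C@@H]1[C@H](OC(=O)/C(C)=C/C)[C@@H]2O[C@]2(C)[C@H](O)[C@H]1OC(C)=O)[C@H](C[C@@H]1OC(C)(C)OC1(C)C)OC(=O)/C(C)=C/C | intermediate
22 | 1α-acetoxy-3β,4β-epoxy-2-ketone 5β,8-bis-tiglate 10,11-acetonide | C=C([C@@H]1[C@H](OC(=O)/C(C)=C/C)[C@@H]2O[C@]2(C)C(=O)[C@H]1OC(C)=O)[C@H](C[C@@H]1OC(C)(C)OC1(C)C)OC(=O)/C(C)=C/C | intermediate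
23 | (10S)-10,11-diol of 22 | C=C([C@@H]1[C@H](OC(=O)/C(C)=C/C)[C@@H]2O[C@]2(C)C(=O)[C@H]1OC(C)=O)[C@H](C[C@H](O)C(C)(C)O)OC(=O)/C(C)=C/C | intermediate
24 | C10 triflate of 23 | C=C([C@@H]1[C@H](OC(=O)/C(C)=C/C)[C@@H]2O[C@]2(C)C(=O)[C@H]1OC(C)=O)[C@H](C[C@H](OS(=O)(=O)C(F)(F)F)C(C)(C)O)OC(=O)/C(C)=C/C | intermediate (not isolated)
25 | CNP0407453.3 | C=C([C@@H]1[C@H](OC(=O)/C(C)=C/C)[C@@H]2O[C@]2(C)C(=O)[C@H]1OC(C)=O)[C@H](C[C@H]1OC1(C)C)OC(=O)/C(C)=C/C | target

## Step count and risks

Total: 17 steps (2 for lactone 4, 15 from carvone). Longest linear sequence: 15 steps (5 → 25, steps 3–17).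

Most likely to fail:

Step 5 (Shapiro coupling with the ring enone masked only as its enolate; the product is also prone to oxa-Michael closure and alkene migration). Fallback, from 8 back to 10: reduce the ring ketone of 8 first (NaBH4, CeCl3·7H2O, MeOH, −78 °C) to the cis-allylic alcohol trisylhydrazone F1. Run an ordinary Shapiro reaction on its alkoxide (n-BuLi, 3.2 equiv, THF, −78 → 0 °C) and add the vinyllithium to lactone 4 to give the ring-alcohol hydroxy ketone F2. Re-oxidise only the ring allylic alcohol with MnO2 (CH2Cl2, rt), which returns to 10.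

Step 9 (thermodynamic enolisation with MeMgBr/FeCl3 in the presence of the C8 tiglate). Fallback, from 12 back to 18: keep C8 as a silyl ether during the enolisation instead of an ester. Silylate 12 (TBSCl, imidazole, DMF) to the C8 silyl ether F3, then enolise and silylate as in step 9 to the siloxy diene F4. Run the same singlet-oxygen cycloaddition, PPh3 reduction and mild acid work-up to the 5α-alcohol F5, and invert with tiglic acid, PPh3 and DIAD to the 5β-tiglate silyl ether F6. Remove the silyl group (HF·pyridine, THF) to the C8 alcohol F7 and acylate with tigloyl chloride/DMAP, which returns to 18.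

Step 11 (Mitsunobu at a hindered allylic carbinol; elimination towards a dienone/phenol competes). Fallback, from 17 back to 18: separate activation from displacement. Convert 17 with MsCl/Et3N (CH2Cl2, −20 °C) into the 5α-mesylate F8 and displace it with cesium tiglate (tiglic acid, Cs2CO3, 18-crown-6, toluene, rt) with inversion, which returns to 18.

## Further compounds

F1 | step 5 | 2β-alcohol (cis to the C6 substituent) of trisylhydrazone 8 | C/C(=N\NS(=O)(=O)c1c(C(C)C)cc(C(C)C)cc1C(C)C)[C@@H]1CC=C(C)[C@H](O)C1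
F2 | step 5 | 2β-alcohol analogue of 10 (ring allylic alcohol, 8-ketone, 10S,11-diol) | C=C([C@@H]1CC=C(C)[C@H](O)C1)C(=O)C[C@H](O)C(C)(C)O
F3 | step 9 | 8-O-tert-butyldimethylsilyl ether of 12 | C=C([C@@H]1CC=C(C)C(=O)C1)[C@H](C[C@@H]1OC(C)(C)OC1(C)C)O[Si](C)(C)C(C)(C)C
F4 | step 9 | linear trimethylsilyl dienol ether of F3 | C=C([C@@H]1C=CC(C)=C(O[Si](C)(C)C)C1)[C@H](C[C@@H]1OC(C)(C)OC1(C)C)O[Si](C)(C)C(C)(C)C
F5 | step 9 | 5α-hydroxy enone, 8-O-silyl ether | C=C([C@@H]1[C@@H](O)C=C(C)C(=O)C1)[C@H](C[C@@H]1OC(C)(C)OC1(C)C)O[Si](C)(C)C(C)(C)C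
F6 | step 9 | 5β-tiglate enone, 8-O-silyl ether | C=C([C@@H]1[C@H](OC(=O)/C(C)=C/C)C=C(C)C(=O)C1)[C@H](C[C@@H]1OC(C)(C)OC1(C)C)O[Si](C)(C)C(C)(C)C
F7 | step 9 | 5β-tiglate enone with free 8S-hydroxyl | C=C([C@@H]1[C@H](OC(=O)/C(C)=C/C)C=C(C)C(=O)C1)[C@H](C[C@@H]1OC(C)(C)OC1(C)C)O
F8 | step 11 | 5α-mesylate of 17 | C=C([C@@H]1[C@@H](OS(C)(=O)=O)C=C(C)C(=O)C1)[C@H](C[C@@H]1OC(C)(C)OC1(C)C)OC(=O)/C(C)=C/C
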